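## The problem

Alpinnanin C (23) joins a 1,7-diarylheptanoid to a chalcone through a single carbon–carbon bond: heptanoid C3, a methine that is both benzylic and allylic, is bonded to C3' of ring A, the position between the free hydroxyls at C2' and C4' (heptanoid numbering C1 to C7 from the 4-hydroxyphenyl end, C5 the carbinol; ring A numbering C1' cinnamoyl, C6' methoxy). Ring A carries substituents at five of its six carbons, so the chain must be attached to a 2,6-dioxygenated aryl carbon and the cinnamoyl group must enter between the C2' oxygen and the C6' methoxy group. The two stereocentres, C3 (R) and C5 (S), are 1,3-related across the C4 methylene in an open chain and neither can be relied on to control the other, so the pair must come from one event or from reagent control. C3 is the fragile centre: its hydrogen is doubly activated, and base, a metal hydride or acid can epimerise it or move the C1=C2 double bond into conjugation with ring A. The 2'-hydroxychalcone closes to a flavanone under acid or base and is a Michael acceptor, and the 4-hydroxystyrene and the phloroglucinol-type ring A are sensitive to acid, electrophiles and oxidants, so the enone should arrive late and the final unmasking must be mild. What opens the molecule is the C3–C4–C5 triad: an allylic, aryl-bearing C3, one methylene and a heteroatom on C5 is the pattern left when an aryl-substituted allyl electrophile is attacked by a vinylboron ate complex and a group migrates from boron to carbon. Before acylation, ring A with its C2'/C4' oxygen pair is locally symmetric about the C3'–C6' axis, so the aryl allyl partner is simple and the later acylation has no regiochemistry.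

## Retrosynthesis

**23 to 22 (no skeletal bond cut).** The last operation should only remove protecting groups, so 23 is traced to 22, with the three phenols as methoxymethyl ethers and the C5 hydroxyl as a tert-butyldimethylsilyl ether. Acetal ethers are chosen for ring A because they direct the lithiation that opens the route and survive organolithiums, hydride, alkaline peroxide, NBS and the ruthenium catalyst. They leave under the same mild acid as the silyl ether. The forward step must free four hydroxyls without closing the chalcone to a flavanone.

**22 to 19 and 20 (cut C1'–C=O).** Friedel–Crafts acylation would need Lewis acid, which strips the acetals and promotes flavanone formation. Building the enone by aldol condensation costs two steps. Addition of aryllithium 21 to the N-methoxy-N-methylamide 20 brings in the whole cinnamoyl unit at once and releases the enone only on work-up. The aryllithium comes from bromide 19 by halogen–lithium exchange at low temperature, which is gentler towards the C3 hydrogen and the styrene than direct deprotonation of the ring. The forward step asks that exchange and acyl transfer outrun proton transfer from C3.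

**19 to 15 and 18 (cut C1=C2).** The E-styrene is cut by cross-metathesis into the vinyl compound 15 and 4-(methoxymethoxy)styrene 18. The neighbouring option, olefination of a C2 aldehyde, would put a carbonyl next to C3 and risk its racemisation; metathesis never touches C3. The cut is placed after ring bromination, so that NBS never meets the electron-rich styrene, and before acylation, so that the ruthenium carbene never meets the enone. Styrene 18 comes in one flask from commercial 4-acetoxystyrene 16, because an acetate would not survive the aryllithium step.

**15 to 14, 13 and 12 (functional group changes).** Bromide 15 comes from silyl ether 14 by electrophilic bromination; the two open ring positions are equivalent, so only one monobromide can form. Ether 14 comes from alcohol 13, and 13 from boronic ester 12 by oxidation with retention. These steps remove no complexity but carry the C5 oxygen, masked as boron, back to the key step.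

**12 to 7, 9 and 10 (cut C3–C4 and C5–C6; key step).** Ate complex 11, made from vinylboronic ester 10 and 2-phenylethyllithium 9, is allylated at its β-carbon by the allyl iridium complex from carbonate 7 while the phenethyl group migrates to the α-carbon. Cutting C4–C5 instead (aldol or carbonyl addition) would leave a C3 stereocentre to be made separately and then trusted to direct C5 across a methylene. Cutting C3–C3' puts a bond-forming event at the hindered ring carbon. The chosen cut creates both centres and two chain bonds together and leaves three achiral components, two of them commercial. It asks for branched regioselectivity at a di-ortho-substituted aryl allyl terminus, catalyst control of C3, and facial control at the vinyl carbon that becomes C5.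

**7 to 1, and 9 to 8.** Carbonate 7 comes from allylic alcohol 6 and methyl chloroformate, 6 from enoate 5 by hydride reduction, 5 from aldehyde 4 by Horner–Wadsworth–Emmons olefination, and 4 from bis-acetal 2 through aryllithium 3, made by lithiation between the two acetal oxygens. Bis-acetal 2 is the protected form of 5-methoxyresorcinol 1. A primary carbonate is preferred to any benzylic leaving group, which would not survive isolation on so electron-rich a ring. Reagent 9 is made from (2-iodoethyl)benzene 8; the iodide is taken in place of the bromide so that exchange outruns elimination to styrene.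

## Roads not taken

**Alternative 1:** Ring A is built rather than bought. The cut runs through C2'–C3', C4'–C5' and C1'–C2'. Heating 3-methoxycyclobut-2-en-1-one A1 with the triisopropylsilyl ynol ether A2, which already carries the whole chain at its propargylic carbon C3, would proceed by ketene–alkyne [2+2] addition, ring opening and 6π electrocyclisation to the resorcinol mono(silyl) ether A3.
- Merits: the ring substitution pattern is fixed by the mechanism, no metal is used, and no asymmetric step has to take place beside a di-ortho-substituted arene.
- Weak points: the stereochemical problem is untouched. A2 must first be made with both centres in place, and its C3 is propargylic and allylic, more prone to prototropic isomerisation than in 23. The ynol ether must be generated by strongly basic chemistry next to that centre and then heated. A1 is not a stock chemical. The differentiation of the two ring oxygens in A3 is of no use here, since both end as free hydroxyls.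
- Comparison: this road is better at avoiding the hindered aryl allyl electrophile, which is the main liability of the chosen catalytic step. Against that, the chosen plan makes both stereocentres and two chain bonds in one catalytic step from achiral, purchasable partners, whereas here they need a separate multi-step sequence before the key step.

**Alternative 2:** The cut is C1'–C2'. In the 3-acyl δ-lactone A4, O5 is the ring oxygen and C2' the lactone carbonyl. Mg(OCH3)2 would deprotonate the side chain at C1', Claisen attack on the lactone carbonyl would close and aromatise ring A, and O5 would be released as the free C5 hydroxyl of acetophenone A5.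
- Merits: the lactone holds C3 and C5 in one six-membered ring, and the trans relationship required can be set by conjugate addition to a 6-substituted dihydropyranone. That is a safer relay than the open transition state on which the chosen plan depends. The acyl carbon at C1' is built in, so no halogenation and lithiation of ring A are needed, and C5 needs no protecting group.
- Weak points: A4 is a polycarbonyl compound with a β-methoxy enone. Its assembly by C-acylation of a lactone enolate, its tautomers and its competing closures (pyrone formation, aldol closure) are hard to control, and the position of the methyl ether must be fixed in the open chain. The product is only the acetyl compound, so a Claisen–Schmidt condensation on a polyphenol still follows.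
- Comparison: this road is stronger on 1,3-stereocontrol and on the C1' substituent. The chosen plan sets against it stable, simple intermediates and a short, catalytic access to 12.

**Alternative 3:** C3 is assembled by two successive 1,2-shifts on boron, cutting C3'–C3 and C3–C2. Carbamate A7, carrying the C5 silyl ether, would be lithiated at C3 with sec-butyllithium and sparteine and added to the ring A boronic ester A6, whereupon the aryl group migrates. In the same pot the (Z)-alkenyllithium A8 is added and an iodine-induced Zweifel olefination gives the protected E-alkene A9.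
- Merits: each centre is under independent reagent control, so the 1,3-relationship is not in doubt. The E-styrene and its phenol arrive directly, with no metathesis on a hindered alkene.
- Weak points: A6 is di-ortho-substituted, so formation of its ate complex with a hindered lithiated carbamate is slow and reversible, which erodes selectivity. The resulting benzylic boronic ester must accept a second organolithium at the same crowded boron. A8 must be geometrically pure, the chiral diamine is stoichiometric, and A7 needs its own asymmetric synthesis.
- Comparison: in stereochemical security and in the installation of the styrene this road is better than the chosen one, and it would be the first to turn to if the iridium step failed. The chosen plan sets against it catalytic creation of both centres from achiral commercial components, no prefabricated chiral fragment, and C–C bond formation one atom away from the hindered ring carbon, not at a boron attached to it.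

Key step: step 7

## Route

Assumption (ligand): L is O,O'-(1,1'-binaphthyl-2,2'-diyl) N,N-bis[1-(2-methoxyphenyl)ethyl]phosphoramidite; the antipode that gives 3R is used, its sense of induction being inferred by analogy within this catalyst family and to be confirmed on the first sample.

Assumption (reagent): amide 20 is taken as a purchased reagent.

Chain compounds are named with heptanoid numbering (C1 the alkene terminus, C3 the ring A methine, C5 the boron- or oxygen-bearing carbon, C7 the phenyl-bearing carbon).

Step 1
Reactants: 1 5-methoxyresorcinol
Product: 2 1-methoxy-3,5-bis(methoxymethoxy)benzene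
Conditions: NaH, MOMCl, DMF, 0 °C to rt
Reagents that add atoms: chloromethyl methyl ether, COCCl
Why: Williamson-type O-alkylation of both phenoxides; the acetal ethers direct the next lithiation and are removed together at the end.

Step 2
Reactants: 2 1-methoxy-3,5-bis(methoxymethoxy)benzene
Product: 4 4-methoxy-2,6-bis(methoxymethoxy)benzaldehyde, via aryllithium 3 (not isolated)
Conditions: n-BuLi, THF, 0 °C; DMF, 0 °C to rt; aq NH4Cl
Reagents that add atoms: N,N-dimethylformamide, CN(C)C=O
Why: Directed ortho-metalation; the hydrogen between the two chelating methoxymethoxy groups is removed in preference to those beside the weaker methoxy director, and the aryllithium is formylated.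

Step 3
Reactants: 4 4-methoxy-2,6-bis(methoxymethoxy)benzaldehyde
Product: 5 ethyl (E)-3-[4-methoxy-2,6-bis(methoxymethoxy)phenyl]prop-2-enoate
Conditions: (EtO)2P(O)CH2CO2Et, NaH, THF, 0 °C to rt
Reagents that add atoms: triethyl phosphonoacetate, CCOC(=O)CP(=O)(OCC)OCC
Why: Horner–Wadsworth–Emmons olefination; the stabilised phosphonate anion gives the E-enoate, also with di-ortho-substituted benzaldehydes.

Step 4
Reactants: 5 ethyl (E)-3-[4-methoxy-2,6-bis(methoxymethoxy)phenyl]prop-2-enoate
Product: 6 (E)-3-[4-methoxy-2,6-bis(methoxymethoxy)phenyl]prop-2-en-1-ol
Conditions: i-Bu2AlH, CH2Cl2, −78 °C; aq KNaC4H4O6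
Reagents that add atoms: none
Why: 1,2-reduction of the enoate by the aluminium hydride; the neutral tartrate work-up spares the acid-sensitive, electron-rich cinnamyl alcohol.

Step 5
Reactants: 6 (E)-3-[4-methoxy-2,6-bis(methoxymethoxy)phenyl]prop-2-en-1-ol
Product: 7 (E)-3-[4-methoxy-2,6-bis(methoxymethoxy)phenyl]allyl methyl carbonate
Conditions: ClCO2Me, pyridine, CH2Cl2, 0 °C
Reagents that add atoms: methyl chloroformate, COC(=O)Cl
Why: O-acylation of a primary allylic alcohol under basic conditions; the primary carbonate is stable enough to be purified on amine-deactivated silica.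

Step 6
Reactants: 8 (2-iodoethyl)benzene
Product: 9 2-phenylethyllithium
Conditions: t-BuLi (2 equiv), Et2O/pentane, −78 °C; solution used at once
Reagents that add atoms: tert-butyllithium, [Li]C(C)(C)C
Why: Iodine–lithium exchange on a primary alkyl iodide is faster than E2 elimination to styrene; the second equivalent of t-BuLi destroys the tert-butyl iodide formed.

Step 7
Reactants: 7 (E)-3-[4-methoxy-2,6-bis(methoxymethoxy)phenyl]allyl methyl carbonate; 9 2-phenylethyllithium; 10 vinylboronic acid pinacol ester
Product: 12 2-[(3R,5S)-3-[4-methoxy-2,6-bis(methoxymethoxy)phenyl]-7-phenylhept-1-en-5-yl]-4,4,5,5-tetramethyl-1,3,2-dioxaborolane, via lithium ate complex 11 (not isolated)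
Conditions: 10, 9, THF, −78 °C to rt; then 7, [Ir(cod)Cl]2 (2.5 mol %), L (5 mol %, preactivated with n-PrNH2), THF, rt
Reagents that add atoms: none
Why: The activated iridium phosphoramidite complex ionises carbonate 7 to a cationic allyl complex of trivalent iridium, the vinyl group of ate complex 11 attacks its aryl-bearing terminus on the face away from the metal (bond C3–C4), and as charge develops next to boron the phenethyl group shifts from boron to carbon anti-periplanar to the new bond (bond C5–C6). The closest known reaction type is the iridium-catalysed enantioselective allylation of alkenylboron ate complexes with 1,2-metalate shift, a conjunctive three-component coupling. No ring is closed. C3 is set by the ligand, which leaves one face of the allyl terminus open; the ligand arms carry ortho-methoxyphenyl groups because this variant accepts ortho-substituted aryl allyl carbonates. C5 is set in the same event: addition and migration are anti across the former double bond, so its configuration depends only on which face of the vinyl group meets C3, and the open transition state that turns the pinacolatoboron unit away from ring A and the ligand is expected to lead to the 3,5-anti (3R,5S) isomer. The step needs attack at the substituted allyl terminus, which this catalyst class delivers and the three donor oxygens of ring A reinforce by concentrating positive charge at the benzylic carbon. It also needs migration of the alkyl group and not of a pinacol oxygen, the normal behaviour of such ate complexes, and an intact ate complex, which the absence of acid and of free organolithium secures.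

Step 8
Reactants: 12 2-[(3R,5S)-3-[4-methoxy-2,6-bis(methoxymethoxy)phenyl]-7-phenylhept-1-en-5-yl]-4,4,5,5-tetramethyl-1,3,2-dioxaborolane
Product: 13 (3R,5S)-3-[4-methoxy-2,6-bis(methoxymethoxy)phenyl]-7-phenylhept-1-en-5-ol
Conditions: H2O2 (30%), NaOH (aq), THF, 0 °C to rt
Reagents that add atoms: hydrogen peroxide, OO
Why: Oxidation of the carbon–boron bond; hydroperoxide adds to boron and the alkyl group migrates to oxygen with retention, so C5 keeps its configuration, while the terminal alkene and the acetals are inert.

Step 9
Reactants: 13 (3R,5S)-3-[4-methoxy-2,6-bis(methoxymethoxy)phenyl]-7-phenylhept-1-en-5-ol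
Product: 14 (3R,5S)-5-(tert-butyldimethylsilyloxy)-3-[4-methoxy-2,6-bis(methoxymethoxy)phenyl]-7-phenylhept-1-ene
Conditions: TBSCl, imidazole, DMF, rt
Reagents that add atoms: tert-butyldimethylsilyl chloride, CC(C)(C)[Si](C)(C)Cl
Why: Silylation of the secondary alcohol; the ether prevents bromoetherification in step 10 and alkoxide formation in step 13 and falls in the final acid step.

Step 10
Reactants: 14 (3R,5S)-5-(tert-butyldimethylsilyloxy)-3-[4-methoxy-2,6-bis(methoxymethoxy)phenyl]-7-phenylhept-1-ene
Product: 15 (3R,5S)-3-[3-bromo-4-methoxy-2,6-bis(methoxymethoxy)phenyl]-5-(tert-butyldimethylsilyloxy)-7-phenylhept-1-ene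
Conditions: NBS (1.0 equiv), CH2Cl2, −78 to −20 °C, dark
Reagents that add atoms: N-bromosuccinimide, O=C1CCC(=O)N1Br
Why: Electrophilic aromatic bromination of a phloroglucinol triether; the two open ring positions are equivalent, the first bromine deactivates the ring against a second, and the monosubstituted alkene is far less nucleophilic than the arene.

Step 11
Reactants: 16 4-acetoxystyrene
Product: 18 1-(methoxymethoxy)-4-vinylbenzene, via potassium 4-vinylphenoxide 17 (not isolated)
Conditions: KOt-Bu, THF, 0 °C; then MOMCl, 0 °C to rt
Reagents that add atoms: chloromethyl methyl ether, COCCl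
Why: Acyl transfer from the aryl acetate to tert-butoxide frees the phenoxide, which is O-alkylated in the same flask, so the polymerisation-prone free vinylphenol is never isolated.

Step 12
Reactants: 15 (3R,5S)-3-[3-bromo-4-methoxy-2,6-bis(methoxymethoxy)phenyl]-5-(tert-butyldimethylsilyloxy)-7-phenylhept-1-ene; 18 1-(methoxymethoxy)-4-vinylbenzene
Product: 19 (1E,3R,5S)-3-[3-bromo-4-methoxy-2,6-bis(methoxymethoxy)phenyl]-5-(tert-butyldimethylsilyloxy)-1-[4-(methoxymethoxy)phenyl]-7-phenylhept-1-ene
Conditions: second-generation Hoveyda–Grubbs catalyst RuCl2(H2IMes)(=CH-C6H4-2-O-i-Pr) (5–10 mol %), 18 (4 equiv), 2,6-dichloro-1,4-benzoquinone (10 mol %), CH2Cl2, 40 °C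
Reagents that add atoms: none
Why: Olefin cross-metathesis; the styrene is used in excess and its homodimer re-enters the cycle, the E-alkene results from thermodynamic control, and the quinone suppresses ruthenium hydride isomerisation that would move the alkene towards ring A and erase C3.

Step 13
Reactants: 19 (1E,3R,5S)-3-[3-bromo-4-methoxy-2,6-bis(methoxymethoxy)phenyl]-5-(tert-butyldimethylsilyloxy)-1-[4-(methoxymethoxy)phenyl]-7-phenylhept-1-ene; 20 (E)-N-methoxy-N-methyl-3-phenylprop-2-enamide
Product: 22 (E)-1-[3-[(1E,3R,5S)-5-(tert-butyldimethylsilyloxy)-1-[4-(methoxymethoxy)phenyl]-7-phenylhept-1-en-3-yl]-6-methoxy-2,4-bis(methoxymethoxy)phenyl]-3-phenylprop-2-en-1-one, via aryllithium 21 (not isolated)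
Conditions: t-BuLi (2 equiv), THF, −78 °C; then 20, −78 to 0 °C; aq NH4Cl
Reagents that add atoms: none
Why: Bromine–lithium exchange at −78 °C is faster than deprotonation at C3 or addition to the styrene, and the aryllithium adds to the amide carbonyl to give a chelated tetrahedral intermediate (Weinreb ketone synthesis) that releases the enone only on work-up, so neither over-addition nor conjugate addition to the product can occur.

Step 14
Reactants: 22 (E)-1-[3-[(1E,3R,5S)-5-(tert-butyldimethylsilyloxy)-1-[4-(methoxymethoxy)phenyl]-7-phenylhept-1-en-3-yl]-6-methoxy-2,4-bis(methoxymethoxy)phenyl]-3-phenylprop-2-en-1-one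
Product: 23 (E)-1-[2,4-dihydroxy-3-[(1E,3R,5S)-5-hydroxy-1-(4-hydroxyphenyl)-7-phenylhept-1-en-3-yl]-6-methoxyphenyl]-3-phenylprop-2-en-1-one (alpinnanin C)
Conditions: HCl (3 M aq), MeOH, rt
Reagents that add atoms: none
Why: Acid-catalysed acetal exchange with methanol removes the three methoxymethyl ethers and methanolysis removes the silyl ether; this unmasking is standard for methoxymethyl-protected 2'-hydroxy-6'-methoxychalcones that carry acid-sensitive alkenes, and neither stereocentre is touched.

## Compound list

1 | 5-methoxyresorcinol | COc1cc(O)cc(O)c1 | starting material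
2 | 1-methoxy-3,5-bis(methoxymethoxy)benzene | COCOc1cc(OC)cc(OCOC)c1 | intermediate
3 | 4-methoxy-2,6-bis(methoxymethoxy)phenyllithium | COCOc1cc(OC)cc(OCOC)c1[Li] | intermediate (not isolated)
4 | 4-methoxy-2,6-bis(methoxymethoxy)benzaldehyde | COCOc1cc(OC)cc(OCOC)c1C=O | intermediate
5 | ethyl (E)-3-[4-methoxy-2,6-bis(methoxymethoxy)phenyl]prop-2-enoate | CCOC(=O)/C=C/c1c(OCOC)cc(OC)cc1OCOC | intermediate
6 | (E)-3-[4-methoxy-2,6-bis(methoxymethoxy)phenyl]prop-2-en-1-ol | OC/C=C/c1c(OCOC)cc(OC)cc1OCOC | intermediate
7 | (E)-3-[4-methoxy-2,6-bis(methoxymethoxy)phenyl]allyl methyl carbonate | COC(=O)OC/C=C/c1c(OCOC)cc(OC)cc1OCOC | intermediate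
8 | (2-iodoethyl)benzene | ICCc1ccccc1 | starting material
9 | 2-phenylethyllithium | [Li]CCc1ccccc1 | intermediate
10 | vinylboronic acid pinacol ester | C=CB1OC(C)(C)C(C)(C)O1 | starting material
11 | lithium (2-phenylethyl)(vinyl)(pinacolato)borate | [Li+].C=C[B-]1(CCc2ccccc2)OC(C)(C)C(C)(C)O1 | intermediate (not isolated)
12 | 2-[(3R,5S)-3-[4-methoxy-2,6-bis(methoxymethoxy)phenyl]-7-phenylhept-1-en-5-yl]-4,4,5,5-tetramethyl-1,3,2-dioxaborolane | COc1cc(OCOC)c([C@@H](C=C)C[C@@H](B2OC(C)(C)C(C)(C)O2)CCc2ccccc2)c(OCOC)c1 | intermediate
13 | (3R,5S)-3-[4-methoxy-2,6-bis(methoxymethoxy)phenyl]-7-phenylhept-1-en-5-ol | COc1cc(OCOC)c([C@@H](C=C)C[C@@H](O)CCc2ccccc2)c(OCOC)c1 | intermediate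
14 | (3R,5S)-5-(tert-butyldimethylsilyloxy)-3-[4-methoxy-2,6-bis(methoxymethoxy)phenyl]-7-phenylhept-1-ene | COc1cc(OCOC)c([C@@H](C=C)C[C@@H](O[Si](C)(C)C(C)(C)C)CCc2ccccc2)c(OCOC)c1 | intermediate
15 | (3R,5S)-3-[3-bromo-4-methoxy-2,6-bis(methoxymethoxy)phenyl]-5-(tert-butyldimethylsilyloxy)-7-phenylhept-1-ene | COc1cc(OCOC)c([C@@H](C=C)C[C@@H](O[Si](C)(C)C(C)(C)C)CCc2ccccc2)c(OCOC)c1Br | intermediate
16 | 4-acetoxystyrene | C=Cc1ccc(OC(C)=O)cc1 | starting material
17 | potassium 4-vinylphenoxide | [K+].[O-]c1ccc(C=C)cc1 | intermediate (not isolated)
18 | 1-(methoxymethoxy)-4-vinylbenzene | C=Cc1ccc(OCOC)cc1 | intermediate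
19 | (1E,3R,5S)-3-[3-bromo-4-methoxy-2,6-bis(methoxymethoxy)phenyl]-5-(tert-butyldimethylsilyloxy)-1-[4-(methoxymethoxy)phenyl]-7-phenylhept-1-ene | COc1cc(OCOC)c([C@@H](/C=C/c2ccc(OCOC)cc2)C[C@@H](O[Si](C)(C)C(C)(C)C)CCc2ccccc2)c(OCOC)c1Br | intermediate
20 | (E)-N-methoxy-N-methyl-3-phenylprop-2-enamide | CON(C)C(=O)/C=C/c1ccccc1 | starting material
21 | aryllithium from 19 (lithium in place of bromine at C1') | COc1cc(OCOC)c([C@@H](/C=C/c2ccc(OCOC)cc2)C[C@@H](O[Si](C)(C)C(C)(C)C)CCc2ccccc2)c(OCOC)c1[Li] | intermediate (not isolated)
22 | (E)-1-[3-[(1E,3R,5S)-5-(tert-butyldimethylsilyloxy)-1-[4-(methoxymethoxy)phenyl]-7-phenylhept-1-en-3-yl]-6-methoxy-2,4-bis(methoxymethoxy)phenyl]-3-phenylprop-2-en-1-one | COc1cc(OCOC)c([C@@H](/C=C/c2ccc(OCOC)cc2)C[C@@H](O[Si](C)(C)C(C)(C)C)CCc2ccccc2)c(OCOC)c1C(=O)/C=C/c1ccccc1 | intermediate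
23 | alpinnanin C, (E)-1-[2,4-dihydroxy-3-[(1E,3R,5S)-5-hydroxy-1-(4-hydroxyphenyl)-7-phenylhept-1-en-3-yl]-6-methoxyphenyl]-3-phenylprop-2-en-1-one | COc1cc(O)c([C@@H](/C=C/c2ccc(O)cc2)C[C@@H](O)CCc2ccccc2)c(O)c1C(=O)/C=C/c1ccccc1 | target

## Step count and risks

Total: 14 steps. Longest linear sequence: 12 steps from 1 (steps 1 to 5, 7 to 10 and 12 to 14); steps 6 and 11 are side branches.

**Step 7 (key step).** The most likely failure is poor facial selectivity at the vinyl carbon that becomes C5. The 1,3-relationship rests on an open transition state, and the two ortho substituents of ring A may change which face of the alkene is presented, so the 5-epimer could be a main or even the major product. The same crowding could slow attack at the branched terminus. Fallback: setting out from 7, the coupling is run unchanged and the epimeric 2-[(3R,5R)-3-[4-methoxy-2,6-bis(methoxymethoxy)phenyl]-7-phenylhept-1-en-5-yl]-4,4,5,5-tetramethyl-1,3,2-dioxaborolane F1 is oxidised with alkaline H2O2 to (3R,5R)-3-[4-methoxy-2,6-bis(methoxymethoxy)phenyl]-7-phenylhept-1-en-5-ol F2. After separation from any 13, this alcohol is inverted by Mitsunobu reaction (4-nitrobenzoic acid, PPh3, diisopropyl azodicarboxylate) to (3R,5S)-3-[4-methoxy-2,6-bis(methoxymethoxy)phenyl]-7-phenylhept-1-en-5-yl 4-nitrobenzoate F3. Methanolysis (K2CO3, MeOH) returns the route to 13. C5 is then fixed by an invertive substitution, not by the catalyst.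

**Step 12.** The most likely failure is slow metathesis, because the vinyl group sits on a tertiary allylic carbon beside a di-ortho-substituted arene. A long reaction time then invites alkene migration and loss of C3. Fallback: setting out from 15, a Heck arylation with 1-iodo-4-(methoxymethoxy)benzene (Pd(OAc)2, n-Bu4NCl, NaHCO3, DMF, 70 °C) joins the aryl group to the unhindered terminal carbon and gives 19 directly. The electron-rich, hindered ring A bromide is not expected to compete with the aryl iodide in oxidative addition. No new compound is made on the way.

**Step 13.** The most likely failure is slow acyl transfer from the amide to the di-ortho-substituted aryllithium. That leaves time for proton transfer from the doubly activated C3–H, with racemisation or alkene migration. Fallback: setting out from aryllithium 21, cinnamaldehyde is used as a faster electrophile at −78 °C and gives (E)-1-[3-[(1E,3R,5S)-5-(tert-butyldimethylsilyloxy)-1-[4-(methoxymethoxy)phenyl]-7-phenylhept-1-en-3-yl]-6-methoxy-2,4-bis(methoxymethoxy)phenyl]-3-phenylprop-2-en-1-ol F4 as a mixture of carbinol epimers. Oxidation of this allylic, benzylic alcohol with MnO2 returns the route to 22.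

**Step 14.** The most likely failure is acid-promoted ring closure while the last acetal is still being cleaved. The 2'-hydroxychalcone can close to the flavanone, and a hydroxyl can add to the protonated hydroxystyrene. Fallback: setting out from 19, bromine–lithium exchange and addition to N-methoxy-N-methylacetamide give 1-[3-[(1E,3R,5S)-5-(tert-butyldimethylsilyloxy)-1-[4-(methoxymethoxy)phenyl]-7-phenylhept-1-en-3-yl]-6-methoxy-2,4-bis(methoxymethoxy)phenyl]ethan-1-one F5. Acid methanolysis, now with no enone present, gives 1-[2,4-dihydroxy-3-[(1E,3R,5S)-5-hydroxy-1-(4-hydroxyphenyl)-7-phenylhept-1-en-3-yl]-6-methoxyphenyl]ethan-1-one F6. A Claisen–Schmidt condensation with benzaldehyde (KOH, EtOH, rt) then forms the chalcone as its phenolate, which does not cyclise, and arrives at 23.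

## Further compounds

F1 | step 7 | 2-[(3R,5R)-3-[4-methoxy-2,6-bis(methoxymethoxy)phenyl]-7-phenylhept-1-en-5-yl]-4,4,5,5-tetramethyl-1,3,2-dioxaborolane | COc1cc(OCOC)c([C@@H](C=C)C[C@H](B2OC(C)(C)C(C)(C)O2)CCc2ccccc2)c(OCOC)c1
F2 | step 7 | (3R,5R)-3-[4-methoxy-2,6-bis(methoxymethoxy)phenyl]-7-phenylhept-1-en-5-ol | COc1cc(OCOC)c([C@@H](C=C)C[C@H](O)CCc2ccccc2)c(OCOC)c1
F3 | step 7 | (3R,5S)-3-[4-methoxy-2,6-bis(methoxymethoxy)phenyl]-7-phenylhept-1-en-5-yl 4-nitrobenzoate | COc1cc(OCOC)c([C@@H](C=C)C[C@@H](OC(=O)c2ccc([N+](=O)[O-])cc2)CCc2ccccc2)c(OCOC)c1
F0 | step 12 | none | none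
F4 | step 13 | (E)-1-[3-[(1E,3R,5S)-5-(tert-butyldimethylsilyloxy)-1-[4-(methoxymethoxy)phenyl]-7-phenylhept-1-en-3-yl]-6-methoxy-2,4-bis(methoxymethoxy)phenyl]-3-phenylprop-2-en-1-ol (both carbinol epimers) | COc1cc(OCOC)c([C@@H](/C=C/c2ccc(OCOC)cc2)C[C@@H](O[Si](C)(C)C(C)(C)C)CCc2ccccc2)c(OCOC)c1C(O)/C=C/c1ccccc1
F5 | step 14 | 1-[3-[(1E,3R,5S)-5-(tert-butyldimethylsilyloxy)-1-[4-(methoxymethoxy)phenyl]-7-phenylhept-1-en-3-yl]-6-methoxy-2,4-bis(methoxymethoxy)phenyl]ethan-1-one | COc1cc(OCOC)c([C@@H](/C=C/c2ccc(OCOC)cc2)C[C@@H](O[Si](C)(C)C(C)(C)C)CCc2ccccc2)c(OCOC)c1C(C)=O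
F6 | step 14 | 1-[2,4-dihydroxy-3-[(1E,3R,5S)-5-hydroxy-1-(4-hydroxyphenyl)-7-phenylhept-1-en-3-yl]-6-methoxyphenyl]ethan-1-one | COc1cc(O)c([C@@H](/C=C/c2ccc(O)cc2)C[C@@H](O)CCc2ccccc2)c(O)c1C(C)=O
A1 | alternative 1 | 3-methoxycyclobut-2-en-1-one | COC1=CC(=O)C1
A2 | alternative 1 | [(3R,5S)-5-(tert-butyldimethylsilyloxy)-3-[(E)-2-[4-(methoxymethoxy)phenyl]ethenyl]-7-phenylhept-1-ynoxy]triisopropylsilane | CC(C)[Si](C(C)C)(C(C)C)OC#C[C@@H](/C=C/c1ccc(OCOC)cc1)C[C@@H](O[Si](C)(C)C(C)(C)C)CCc1ccccc1
A3 | alternative 1 | 2-[(1E,3R,5S)-5-(tert-butyldimethylsilyloxy)-1-[4-(methoxymethoxy)phenyl]-7-phenylhept-1-en-3-yl]-5-methoxy-3-(triisopropylsilyloxy)phenol | COc1cc(O)c([C@@H](/C=C/c2ccc(OCOC)cc2)C[C@@H](O[Si](C)(C)C(C)(C)C)CCc2ccccc2)c(O[Si](C(C)C)(C(C)C)C(C)C)c1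
A4 | alternative 2 | 4,6-trans-3-(3-methoxy-5-oxohex-2-enoyl)-4-[(E)-2-[4-(methoxymethoxy)phenyl]ethenyl]-6-(2-phenylethyl)tetrahydropyran-2-one (heptanoid C3 and C5 as in 23; acyl-bearing carbon and enol ether geometry undefined) | CC(=O)CC(OC)=CC(=O)C1C(=O)O[C@@H](CCc2ccccc2)C[C@@H]1/C=C/c1ccc(OCOC)cc1
A5 | alternative 2 | 1-[2,4-dihydroxy-3-[(1E,3R,5S)-5-hydroxy-1-[4-(methoxymethoxy)phenyl]-7-phenylhept-1-en-3-yl]-6-methoxyphenyl]ethan-1-one | COc1cc(O)c([C@@H](/C=C/c2ccc(OCOC)cc2)C[C@@H](O)CCc2ccccc2)c(O)c1C(C)=O
A6 | alternative 3 | 2-[4-methoxy-2,6-bis(methoxymethoxy)phenyl]-4,4,5,5-tetramethyl-1,3,2-dioxaborolane | COc1cc(OCOC)c(B2OC(C)(C)C(C)(C)O2)c(OCOC)c1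
A7 | alternative 3 | (3S)-3-(tert-butyldimethylsilyloxy)-5-phenylpentyl N,N-diisopropylcarbamate | CC(C)N(C(C)C)C(=O)OCC[C@@H](O[Si](C)(C)C(C)(C)C)CCc1ccccc1
A8 | alternative 3 | (Z)-2-[4-(tert-butyldimethylsilyloxy)phenyl]ethenyllithium | [Li]/C=C\c1ccc(O[Si](C)(C)C(C)(C)C)cc1
A9 | alternative 3 | (1E,3R,5S)-5-(tert-butyldimethylsilyloxy)-1-[4-(tert-butyldimethylsilyloxy)phenyl]-3-[4-methoxy-2,6-bis(methoxymethoxy)phenyl]-7-phenylhept-1-ene | COc1cc(OCOC)c([C@@H](/C=C/c2ccc(O[Si](C)(C)C(C)(C)C)cc2)C[C@@H](O[Si](C)(C)C(C)(C)C)CCc2ccccc2)c(OCOC)c1
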